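**Plan**

1. Ring locants used for every six-membered-ring compound: C1 = ring C=O, C2 = ring CH=, C3 = carbon bearing CH2OAc, C4 = CHOH, C5 = epoxide CH, C6 = epoxide carbon bearing the C15 chain.
2. Retrosynthesis: C4–OH ⇒ C4 ketone ⇒ C4 dimethyl ketal; epoxide ⇒ C5=C6 of a quinone monoketal ⇒ 4-methoxyphenol; then ring bond C1–C6 is cut (6π-electrocyclisation in reverse) and the four-membered ring C1–C2–C3–C4 is re-formed; further cuts at C4–C5 (alkenyllithium + ketone), C3–CH2O (alkoxymethyllithium + vinylogous ester) and the allyl–vinyl bond of the chain (Stille).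
3. Enabling feature: C1 and C4 both carry oxygen and lie para across the C2=C3 double bond; the array O–C1–C2=C3–C4–O is a 4-alkoxycyclobut-2-enone (ring C1–C4), and C5/C6 are the vinyl group on C4.
4. Forward: the chain vinylstannane is made from farnesyl acetate; two regiodefined carbonyl additions to a squarate-derived dione give the cyclobutenone; heating expands it to the benzene ring with O1 free and O4 methylated, so oxidation in methanol gives the C4 monoketal only; then epoxide, acetate, enedione, carbinol.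
5. Stereochemistry: E-olefins from farnesol and the E-distannane; C5 and C6 from tartrate-mediated, hydroxymethyl-directed nucleophilic epoxidation; C4 from Luche reduction anti to the epoxide oxygen (OH cis to the epoxide).

Key step: step 8

Assumption: L-(+)-diisopropyl tartrate is taken to deliver the required (5S,6R)-epoxide in step 11; if the sense of induction is the opposite, D-(−)-diisopropyl tartrate is used with everything else unchanged.

**Step 1**
Reactants: 1 (2E,6E)-farnesyl acetate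
Product: 2 (2E,6E,10E)-12-hydroxy-3,7,11-trimethyldodeca-2,6,10-trien-1-yl acetate
Conditions: SeO2 (0.1 equiv), t-BuOOH (70% aq.), salicylic acid (0.1 equiv), CH2Cl2, 0 °C to rt, stopped at partial conversion
Reagents that add atoms: tert-butyl hydroperoxide, CC(C)(C)OO (net oxygen source, relayed by catalytic SeO2)
Why: Riley allylic oxidation (ene reaction of SeO2, then [2,3]-sigmatropic shift) should hydroxylate the E-methyl group of the terminal, most electron-rich alkene and give the E-allylic alcohol, the 2,3-alkene being deactivated by the allylic acetate.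

**Step 2**
Reactants: 2 (2E,6E,10E)-12-hydroxy-3,7,11-trimethyldodeca-2,6,10-trien-1-yl acetate
Product: 3 (2E,6E,10E)-12-(tert-butyldimethylsilyloxy)-3,7,11-trimethyldodeca-2,6,10-trien-1-yl acetate
Conditions: TBSCl, imidazole, DMF, rt
Reagents that add atoms: tert-butyldimethylsilyl chloride, CC(C)(C)[Si](C)(C)Cl
Why: Standard silylation of a primary alcohol; the silyl ether should survive organolithium, oxidising and basic steps and is removed in step 13.

**Step 3**
Reactants: 3 (2E,6E,10E)-12-(tert-butyldimethylsilyloxy)-3,7,11-trimethyldodeca-2,6,10-trien-1-yl acetate; 4 (E)-1,2-bis(tributylstannyl)ethene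
Product: 5 tributyl[(1E,4E,8E,12E)-14-(tert-butyldimethylsilyloxy)-5,9,13-trimethyltetradeca-1,4,8,12-tetraen-1-yl]stannane
Conditions: 4 (3 equiv), Pd(dba)2 (5 mol %), LiCl (3 equiv), DMF, 25 to 40 °C; chromatography on Et3N-deactivated silica
Reagents that add atoms: none
Why: Stille coupling of an allylic acetate: zerovalent palladium ionises the acetate to the π-allyl complex, the vinylstannane transmetalates with retention and reductive elimination at the primary allyl terminus should give the skipped diene with the 2E geometry kept (syn–anti isomerisation would need the σ-allyl form at the tertiary carbon), excess 4 suppressing double coupling.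

**Step 4**
Reactants: 6 diisopropyl squarate
Product: 8 3-isopropoxycyclobut-3-ene-1,2-dione, via 4-hydroxy-2,3-diisopropoxycyclobut-2-en-1-one 7 (not isolated)
Conditions: LiAlH(OtBu)3 (1.0 equiv), THF, −78 to −20 °C; then 6 M aq. HCl, CH2Cl2, rt
Reagents that add atoms: water, O (supplies the new carbonyl oxygen)
Why: One equivalent of the bulky hydride reduces one of the two equivalent vinylogous-ester carbonyls, and on acidification the hydroxyl of 7 ionises to an isopropoxy-stabilised cyclobutenyl cation that is hydrated at the distal alkoxy carbon and loses isopropanol (1,3-transposition), which should give the monoalkoxy dione.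

**Step 5**
Reactants: 9 (tributylstannyl)methanol
Product: 10 tributyl{[(4-methoxybenzyl)oxy]methyl}stannane
Conditions: NaH, 4-methoxybenzyl chloride, Bu4NI (cat.), THF/DMF, 0 °C to rt
Reagents that add atoms: 4-methoxybenzyl chloride, COc1ccc(CCl)cc1
Why: Williamson etherification of the stannylmethanol alkoxide; the PMB ether is stable to organolithiums and heat and is removed oxidatively in step 10.

**Step 6**
Reactants: 5 tributyl[(1E,4E,8E,12E)-14-(tert-butyldimethylsilyloxy)-5,9,13-trimethyltetradeca-1,4,8,12-tetraen-1-yl]stannane; 8 3-isopropoxycyclobut-3-ene-1,2-dione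
Product: 13 racemic 4-[(1E,4E,8E,12E)-14-(tert-butyldimethylsilyloxy)-5,9,13-trimethyltetradeca-1,4,8,12-tetraen-1-yl]-3-isopropoxy-4-methoxycyclobut-2-en-1-one, via E-alkenyllithium 11 (not isolated), via lithium alkoxide 12 (not isolated)
Conditions: 5, n-BuLi (0.98 equiv), THF, −78 to −40 °C; added to 8, THF/Et2O, −78 °C; then MeOTf, −78 to −20 °C; product kept cold
Reagents that add atoms: methyl trifluoromethanesulfonate, COS(=O)(=O)C(F)(F)F
Why: Tin–lithium exchange gives the E-alkenyllithium with retention; it should add 1,2 to the ketone-like carbonyl (the one attached to the isopropoxy-bearing carbon) because the other carbonyl is deactivated as a vinylogous ester, and the alkoxide is O-methylated in situ; the new quaternary centre is racemic and is destroyed in step 8.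

**Step 7**
Reactants: 13 racemic 4-alkenyl-3-isopropoxy-4-methoxycyclobut-2-en-1-one (alkenyl as above); 10 tributyl{[(4-methoxybenzyl)oxy]methyl}stannane
Product: 16 racemic 4-[(1E,4E,8E,12E)-14-(tert-butyldimethylsilyloxy)-5,9,13-trimethyltetradeca-1,4,8,12-tetraen-1-yl]-4-methoxy-3-{[(4-methoxybenzyl)oxy]methyl}cyclobut-2-en-1-one, via (4-methoxybenzyloxy)methyllithium 14 (not isolated), via tertiary lithium alkoxide 15 (not isolated)
Conditions: 10, n-BuLi, THF, −78 °C; then 13, −78 °C; then 1 M aq. HCl, THF, 0 °C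
Reagents that add atoms: water, O (supplies the new carbonyl oxygen)
Why: Stork–Danheiser alkylative 1,3-carbonyl transposition: the α-alkoxymethyllithium adds to the vinylogous-ester carbonyl, and dilute acid ionises the tertiary allylic alkoxide 15 towards the isopropoxy-bearing carbon, hydration and loss of isopropanol placing the carbonyl next to the quaternary carbon and CH2OPMB on the future C3 with no regiochemical ambiguity.

**Step 8**
Reactants: 16 racemic 4-alkenyl-4-methoxy-3-{[(4-methoxybenzyl)oxy]methyl}cyclobut-2-en-1-one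
Product: 19 6-[(2E,6E,10E)-12-(tert-butyldimethylsilyloxy)-3,7,11-trimethyldodeca-2,6,10-trien-1-yl]-4-methoxy-3-{[(4-methoxybenzyl)oxy]methyl}phenol (OH on C1), via dienylketene 17 (not isolated), via cyclohexa-2,4-dienone 18 (not isolated)
Conditions: toluene (degassed, 0.02 M), 110 °C
Reagents that add atoms: none
Why: Heating opens the cyclobutenone by 4π-conrotatory cleavage of the C1–C4 σ-bond with the methoxy group turning outward, so the vinyl group comes cis to the ketene carbon in 17; a 6π-disrotatory electrocyclisation then joins the ketene carbon C1 to the vinyl terminus C6, and enolisation of 18 gives the arene. The closest known reaction type is the Liebeskind–Moore ring expansion of 4-alkenyl-4-alkoxy (or hydroxy) cyclobutenones to hydroquinone derivatives. The six-membered ring closes by the 6π-electrocyclisation (bond C1–C6), the four-membered ring being the only ring lost. No stereocentre survives, since the sp3 carbon C6 of 18 is flattened on tautomerisation; what the step fixes is constitution: the cyclobutenone carbons become C1–C4, the vinyl carbons C5 and C6, the free hydroxyl sits on C1 and the methyl ether on C4. The selectivity needed is outward rotation of the donor OMe group, secured by the known torquoselectivity of alkoxy groups at C4 of cyclobutenones, and capture of the ketene by the cis vinyl group ahead of any [2+2] reaction with the chain alkenes, secured by proximity.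

**Step 9**
Reactants: 19 6-(silyloxy-trienyl)-4-methoxy-3-{[(4-methoxybenzyl)oxy]methyl}phenol
Product: 20 6-[(2E,6E,10E)-12-(tert-butyldimethylsilyloxy)-3,7,11-trimethyldodeca-2,6,10-trien-1-yl]-4,4-dimethoxy-3-{[(4-methoxybenzyl)oxy]methyl}cyclohexa-2,5-dien-1-one
Conditions: PhI(OAc)2, NaHCO3, MeOH, 0 °C
Reagents that add atoms: methanol, CO
Why: Oxidative dearomatisation of a 4-methoxyphenol: the phenoxenium-type intermediate is captured by methanol at the methoxy-bearing para carbon, so the ketal should form at C4 only and C1 stays the carbonyl.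

**Step 10**
Reactants: 20 4,4-dimethoxy-3-{[(4-methoxybenzyl)oxy]methyl} dienone
Product: 21 6-[(2E,6E,10E)-12-(tert-butyldimethylsilyloxy)-3,7,11-trimethyldodeca-2,6,10-trien-1-yl]-3-(hydroxymethyl)-4,4-dimethoxycyclohexa-2,5-dien-1-one
Conditions: DDQ, CH2Cl2/pH 7 phosphate buffer, 0 °C
Reagents that add atoms: none
Why: Oxidative PMB ether cleavage (hydride abstraction from the electron-rich benzylic position, hydrolysis of the oxocarbenium ion) should leave the electron-poor dienone, the buffered ketal and the silyl ether untouched.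

**Step 11**
Reactants: 21 3-(hydroxymethyl)-4,4-dimethoxy dienone
Product: 22 (5S,6R)-6-[(2E,6E,10E)-12-(tert-butyldimethylsilyloxy)-3,7,11-trimethyldodeca-2,6,10-trien-1-yl]-5,6-epoxy-3-(hydroxymethyl)-4,4-dimethoxycyclohex-2-en-1-one
Conditions: Ph3COOH, NaN(SiMe3)2, L-(+)-diisopropyl tartrate, 4 Å molecular sieves, toluene, −55 °C
Reagents that add atoms: trityl hydroperoxide, OOC(c1ccccc1)(c1ccccc1)c1ccccc1
Why: Tartrate-mediated Weitz–Scheffer nucleophilic epoxidation: the peroxide, held in a sodium tartrate aggregate bound to the C3 hydroxymethyl alkoxide, should add to the unsubstituted β-carbon C5 (C3 is a substituted β-carbon) and close onto C6, the tartrate choosing the enantioface and setting C5 and C6 together.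

**Step 12**
Reactants: 22 (5S,6R)-epoxy hydroxymethyl monoketal
Product: 23 (5S,6R)-3-(acetoxymethyl)-6-[(2E,6E,10E)-12-(tert-butyldimethylsilyloxy)-3,7,11-trimethyldodeca-2,6,10-trien-1-yl]-5,6-epoxy-4,4-dimethoxycyclohex-2-en-1-one
Conditions: Ac2O, pyridine, DMAP (cat.), CH2Cl2, 0 °C
Reagents that add atoms: acetic anhydride, CC(=O)OC(C)=O
Why: Acylation of the only free hydroxyl; the epoxy ketone and ketal are stable to these mild basic conditions.

**Step 13**
Reactants: 23 (5S,6R)-acetoxymethyl epoxy monoketal silyl ether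
Product: 24 (5S,6R)-3-(acetoxymethyl)-5,6-epoxy-6-[(2E,6E,10E)-12-hydroxy-3,7,11-trimethyldodeca-2,6,10-trien-1-yl]cyclohex-2-ene-1,4-dione
Conditions: 48% aq. HF, MeCN, 0 °C to rt
Reagents that add atoms: water, O (carbonyl oxygen at C4)
Why: Aqueous HF should cleave the primary silyl ether and hydrolyse the dimethyl ketal, while the epoxide, deactivated by the two flanking carbonyl-level carbons, the allylic acetate and the trisubstituted alkenes should survive.

**Step 14**
Reactants: 24 (5S,6R)-epoxy enedione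
Product: 25 (4R,5R,6R)-3-(acetoxymethyl)-5,6-epoxy-4-hydroxy-6-[(2E,6E,10E)-12-hydroxy-3,7,11-trimethyldodeca-2,6,10-trien-1-yl]cyclohex-2-en-1-one (target; OH cis to the epoxide oxygen)
Conditions: NaBH4 (0.35 equiv), CeCl3·7H2O, MeOH/CH2Cl2, −78 °C
Reagents that add atoms: none
Why: Luche reduction should deliver hydride 1,2 to the C4 carbonyl, the less hindered one (C1 is flanked by quaternary C6, whose chain lies on the face anti to the epoxide), and anti to the C5–O bond (Felkin-type), which places the new hydroxyl cis to the epoxide oxygen (4R).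

**Compound list**

1 | (2E,6E)-farnesyl acetate | CC(=O)OC/C=C(\C)CC/C=C(\C)CCC=C(C)C | starting material
2 | (2E,6E,10E)-12-hydroxy-3,7,11-trimethyldodeca-2,6,10-trien-1-yl acetate | CC(=O)OC/C=C(\C)CC/C=C(\C)CC/C=C(\C)CO | intermediate
3 | (2E,6E,10E)-12-(tert-butyldimethylsilyloxy)-3,7,11-trimethyldodeca-2,6,10-trien-1-yl acetate | CC(=O)OC/C=C(\C)CC/C=C(\C)CC/C=C(\C)CO[Si](C)(C)C(C)(C)C | intermediate
4 | (E)-1,2-bis(tributylstannyl)ethene | CCCC[Sn](CCCC)(CCCC)/C=C/[Sn](CCCC)(CCCC)CCCC | starting material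
5 | tributyl[(1E,4E,8E,12E)-14-(tert-butyldimethylsilyloxy)-5,9,13-trimethyltetradeca-1,4,8,12-tetraen-1-yl]stannane | CCCC[Sn](CCCC)(CCCC)/C=C/C/C=C(\C)CC/C=C(\C)CC/C=C(\C)CO[Si](C)(C)C(C)(C)C | intermediate
6 | diisopropyl squarate (3,4-diisopropoxycyclobut-3-ene-1,2-dione) | CC(C)OC1=C(OC(C)C)C(=O)C1=O | starting material
7 | 4-hydroxy-2,3-diisopropoxycyclobut-2-en-1-one (hydride adduct, formed as its alkoxide) | CC(C)OC1=C(OC(C)C)C(O)C1=O | intermediate (not isolated)
8 | 3-isopropoxycyclobut-3-ene-1,2-dione | CC(C)OC1=CC(=O)C1=O | intermediate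
9 | (tributylstannyl)methanol | CCCC[Sn](CCCC)(CCCC)CO | starting material
10 | tributyl{[(4-methoxybenzyl)oxy]methyl}stannane | CCCC[Sn](CCCC)(CCCC)COCc1ccc(OC)cc1 | intermediate
11 | [(1E,4E,8E,12E)-14-(tert-butyldimethylsilyloxy)-5,9,13-trimethyltetradeca-1,4,8,12-tetraen-1-yl]lithium | [Li]/C=C/C/C=C(\C)CC/C=C(\C)CC/C=C(\C)CO[Si](C)(C)C(C)(C)C | intermediate (not isolated)
12 | lithium alkoxide of racemic 4-alkenyl-4-hydroxy-3-isopropoxycyclobut-2-en-1-one (alkenyl as in 11) | CC(C)OC1=CC(=O)C1(O[Li])/C=C/C/C=C(\C)CC/C=C(\C)CC/C=C(\C)CO[Si](C)(C)C(C)(C)C | intermediate (not isolated)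
13 | racemic 4-[(1E,4E,8E,12E)-14-(tert-butyldimethylsilyloxy)-5,9,13-trimethyltetradeca-1,4,8,12-tetraen-1-yl]-3-isopropoxy-4-methoxycyclobut-2-en-1-one | CC(C)OC1=CC(=O)C1(OC)/C=C/C/C=C(\C)CC/C=C(\C)CC/C=C(\C)CO[Si](C)(C)C(C)(C)C | intermediate
14 | {[(4-methoxybenzyl)oxy]methyl}lithium | [Li]COCc1ccc(OC)cc1 | intermediate (not isolated)
15 | lithium alkoxide of 4-alkenyl-3-isopropoxy-4-methoxy-1-{[(4-methoxybenzyl)oxy]methyl}cyclobut-2-en-1-ol (diastereomer mixture, racemic) | CC(C)OC1=CC(O[Li])(COCc2ccc(OC)cc2)C1(OC)/C=C/C/C=C(\C)CC/C=C(\C)CC/C=C(\C)CO[Si](C)(C)C(C)(C)C | intermediate (not isolated)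
16 | racemic 4-[(1E,4E,8E,12E)-14-(tert-butyldimethylsilyloxy)-5,9,13-trimethyltetradeca-1,4,8,12-tetraen-1-yl]-4-methoxy-3-{[(4-methoxybenzyl)oxy]methyl}cyclobut-2-en-1-one | COc1ccc(COCC2=CC(=O)C2(OC)/C=C/C/C=C(\C)CC/C=C(\C)CC/C=C(\C)CO[Si](C)(C)C(C)(C)C)cc1 | intermediate
17 | dienylketene O=C=CH–C(CH2OPMB)=C(OMe)–CH=CH–CH2–chain, ketenyl and vinyl groups cis on the central double bond | COc1ccc(COCC(\C=C=O)=C(OC)\C=C\C/C=C(\C)CC/C=C(\C)CC/C=C(\C)CO[Si](C)(C)C(C)(C)C)cc1 | intermediate (not isolated)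
18 | racemic 6-[(2E,6E,10E)-12-(tert-butyldimethylsilyloxy)-3,7,11-trimethyldodeca-2,6,10-trien-1-yl]-4-methoxy-3-{[(4-methoxybenzyl)oxy]methyl}cyclohexa-2,4-dien-1-one | COc1ccc(COCC2=CC(=O)C(C/C=C(\C)CC/C=C(\C)CC/C=C(\C)CO[Si](C)(C)C(C)(C)C)C=C2OC)cc1 | intermediate (not isolated)
19 | 6-[(2E,6E,10E)-12-(tert-butyldimethylsilyloxy)-3,7,11-trimethyldodeca-2,6,10-trien-1-yl]-4-methoxy-3-{[(4-methoxybenzyl)oxy]methyl}phenol (OH on C1) | COc1ccc(COCc2cc(O)c(C/C=C(\C)CC/C=C(\C)CC/C=C(\C)CO[Si](C)(C)C(C)(C)C)cc2OC)cc1 | intermediate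
20 | 6-[(2E,6E,10E)-12-(tert-butyldimethylsilyloxy)-3,7,11-trimethyldodeca-2,6,10-trien-1-yl]-4,4-dimethoxy-3-{[(4-methoxybenzyl)oxy]methyl}cyclohexa-2,5-dien-1-one | COc1ccc(COCC2=CC(=O)C(C/C=C(\C)CC/C=C(\C)CC/C=C(\C)CO[Si](C)(C)C(C)(C)C)=CC2(OC)OC)cc1 | intermediate
21 | 6-[(2E,6E,10E)-12-(tert-butyldimethylsilyloxy)-3,7,11-trimethyldodeca-2,6,10-trien-1-yl]-3-(hydroxymethyl)-4,4-dimethoxycyclohexa-2,5-dien-1-one | OCC1=CC(=O)C(C/C=C(\C)CC/C=C(\C)CC/C=C(\C)CO[Si](C)(C)C(C)(C)C)=CC1(OC)OC | intermediate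
22 | (5S,6R)-6-[(2E,6E,10E)-12-(tert-butyldimethylsilyloxy)-3,7,11-trimethyldodeca-2,6,10-trien-1-yl]-5,6-epoxy-3-(hydroxymethyl)-4,4-dimethoxycyclohex-2-en-1-one | OCC1=CC(=O)[C@]2(C/C=C(\C)CC/C=C(\C)CC/C=C(\C)CO[Si](C)(C)C(C)(C)C)O[C@@H]2C1(OC)OC | intermediate
23 | (5S,6R)-3-(acetoxymethyl)-6-[(2E,6E,10E)-12-(tert-butyldimethylsilyloxy)-3,7,11-trimethyldodeca-2,6,10-trien-1-yl]-5,6-epoxy-4,4-dimethoxycyclohex-2-en-1-one | CC(=O)OCC1=CC(=O)[C@]2(C/C=C(\C)CC/C=C(\C)CC/C=C(\C)CO[Si](C)(C)C(C)(C)C)O[C@@H]2C1(OC)OC | intermediate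
24 | (5S,6R)-3-(acetoxymethyl)-5,6-epoxy-6-[(2E,6E,10E)-12-hydroxy-3,7,11-trimethyldodeca-2,6,10-trien-1-yl]cyclohex-2-ene-1,4-dione | CC(=O)OCC1=CC(=O)[C@]2(C/C=C(\C)CC/C=C(\C)CC/C=C(\C)CO)O[C@@H]2C1=O | intermediate
25 | (4R,5R,6R)-3-(acetoxymethyl)-5,6-epoxy-4-hydroxy-6-[(2E,6E,10E)-12-hydroxy-3,7,11-trimethyldodeca-2,6,10-trien-1-yl]cyclohex-2-en-1-one | CC(=O)OCC1=CC(=O)[C@]2(C/C=C(\C)CC/C=C(\C)CC/C=C(\C)CO)O[C@@H]2[C@@H]1O | target

**Step count and risks**

Total steps: 14. Longest linear sequence: 12 (steps 1, 2, 3, 6, 7, 8, 9, 10, 11, 12, 13, 14).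

Steps most likely to fail:

- **Step 7.** The basic alkoxymethyllithium may deprotonate or degrade the hindered cyclobutenone instead of adding, or the tertiary allylic methyl ether may ionise during the acid-promoted transposition. The fallback sets out from 6 and 10 and reverses the order of the two carbonyl additions. Organolithium 14 (from 10 and n-BuLi) is added to 6 at −78 °C to give, after NH4Cl quench, 4-hydroxy-2,3-diisopropoxy-4-{[(4-methoxybenzyl)oxy]methyl}cyclobut-2-en-1-one F1. Its remaining carbonyl is reduced with LiAlH(OtBu)3 to 3,4-diisopropoxy-1-{[(4-methoxybenzyl)oxy]methyl}cyclobut-3-ene-1,2-diol F2, which is not isolated and is hydrolysed with aqueous HCl to 3-{[(4-methoxybenzyl)oxy]methyl}cyclobut-3-ene-1,2-dione F3. Alkenyllithium 11 (from 5) should then add to the carbonyl next to the substituted carbon, which is the one whose β-carbon is unsubstituted and which can chelate lithium with the ether oxygen, giving the lithium alkoxide of 4-alkenyl-4-hydroxy-3-{[(4-methoxybenzyl)oxy]methyl}cyclobut-2-en-1-one F4. In situ methylation with MeOTf comes back to the route at 16.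

- **Step 11.** Enantiofacial selectivity may be poor or conversion low, because the α-substituent on C6 slows the ring closure of the peroxy enolate and may loosen the tartrate-bound transition state. The fallback sets out from 21 and moves stereocontrol to a covalently bound auxiliary. Transketalisation with (2R,4R)-pentane-2,4-diol (PPTS, benzene, 40 °C, methanol removed) gives the C4 spiro-ketal of that diol, 6-(silyloxy-trienyl)-3-(hydroxymethyl)cyclohexa-2,5-dien-1-one 4-[(2R,4R)-pentane-2,4-diyl ketal] F5. Diastereoselective Weitz–Scheffer epoxidation (Ph3COOH, KN(SiMe3)2, THF, −78 °C), steered by the axial methyl group of the dioxane, should give the (5S,6R)-5,6-epoxide of that ketal F6; the diol enantiomer is assumed and would be exchanged for its antipode if the sense is opposite. Acetylation (Ac2O, pyridine) gives the (5S,6R)-3-(acetoxymethyl) epoxy ketal F7, and 48% aq. HF in MeCN removes the ketal and the silyl ether, coming back at 24.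

- **Step 14.** Hydride may attack the C1 carbonyl, add in conjugate fashion to the enedione, or approach syn to the epoxide. The fallback sets out from 22 and uses the free C3 hydroxymethyl group to deliver hydride to C4 only. Ketal hydrolysis with montmorillonite K10 in CH2Cl2, which keeps the silyl ether, gives (5S,6R)-6-(silyloxy-trienyl)-5,6-epoxy-3-(hydroxymethyl)cyclohex-2-ene-1,4-dione F8. Evans–Saksena reduction (Me4NBH(OAc)3, MeCN/AcOH, −40 °C), with intramolecular delivery from the alkoxyborohydride on the hydroxymethyl group and attack anti to the epoxide, should give (4R,5R,6R)-6-(silyloxy-trienyl)-5,6-epoxy-4-hydroxy-3-(hydroxymethyl)cyclohex-2-en-1-one F9. Selective acetylation of the primary alcohol (AcCl, 2,4,6-collidine, CH2Cl2, −78 °C) gives the 12-O-silyl ether of the target F10, and HF·pyridine in THF at 0 °C comes back at 25.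

**Further compounds**

F1 | step 7 | 4-hydroxy-2,3-diisopropoxy-4-{[(4-methoxybenzyl)oxy]methyl}cyclobut-2-en-1-one | CC(C)OC1=C(OC(C)C)C(O)(COCc2ccc(OC)cc2)C1=O
F2 | step 7 | 3,4-diisopropoxy-1-{[(4-methoxybenzyl)oxy]methyl}cyclobut-3-ene-1,2-diol | CC(C)OC1=C(OC(C)C)C(O)(COCc2ccc(OC)cc2)C1O
F3 | step 7 | 3-{[(4-methoxybenzyl)oxy]methyl}cyclobut-3-ene-1,2-dione | COc1ccc(COCC2=CC(=O)C2=O)cc1
F4 | step 7 | lithium alkoxide of racemic 4-[(1E,4E,8E,12E)-14-(tert-butyldimethylsilyloxy)-5,9,13-trimethyltetradeca-1,4,8,12-tetraen-1-yl]-4-hydroxy-3-{[(4-methoxybenzyl)oxy]methyl}cyclobut-2-en-1-one | COc1ccc(COCC2=CC(=O)C2(O[Li])/C=C/C/C=C(\C)CC/C=C(\C)CC/C=C(\C)CO[Si](C)(C)C(C)(C)C)cc1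
F5 | step 11 | 6-[(2E,6E,10E)-12-(tert-butyldimethylsilyloxy)-3,7,11-trimethyldodeca-2,6,10-trien-1-yl]-3-(hydroxymethyl)cyclohexa-2,5-dien-1-one 4-[(2R,4R)-pentane-2,4-diyl ketal] | OCC1=CC(=O)C(C/C=C(\C)CC/C=C(\C)CC/C=C(\C)CO[Si](C)(C)C(C)(C)C)=CC12O[C@H](C)C[C@@H](C)O2
F6 | step 11 | (5S,6R)-5,6-epoxide of F5 | OCC1=CC(=O)[C@]2(C/C=C(\C)CC/C=C(\C)CC/C=C(\C)CO[Si](C)(C)C(C)(C)C)O[C@@H]2C13O[C@H](C)C[C@@H](C)O3
F7 | step 11 | (5S,6R)-3-(acetoxymethyl) epoxy ketal (O-acetate of F6) | CC(=O)OCC1=CC(=O)[C@]2(C/C=C(\C)CC/C=C(\C)CC/C=C(\C)CO[Si](C)(C)C(C)(C)C)O[C@@H]2C13O[C@H](C)C[C@@H](C)O3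
F8 | step 14 | (5S,6R)-6-[(2E,6E,10E)-12-(tert-butyldimethylsilyloxy)-3,7,11-trimethyldodeca-2,6,10-trien-1-yl]-5,6-epoxy-3-(hydroxymethyl)cyclohex-2-ene-1,4-dione | OCC1=CC(=O)[C@]2(C/C=C(\C)CC/C=C(\C)CC/C=C(\C)CO[Si](C)(C)C(C)(C)C)O[C@@H]2C1=O
F9 | step 14 | (4R,5R,6R)-6-[(2E,6E,10E)-12-(tert-butyldimethylsilyloxy)-3,7,11-trimethyldodeca-2,6,10-trien-1-yl]-5,6-epoxy-4-hydroxy-3-(hydroxymethyl)cyclohex-2-en-1-one | OCC1=CC(=O)[C@]2(C/C=C(\C)CC/C=C(\C)CC/C=C(\C)CO[Si](C)(C)C(C)(C)C)O[C@@H]2[C@@H]1O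
F10 | step 14 | (4R,5R,6R)-3-(acetoxymethyl)-6-[(2E,6E,10E)-12-(tert-butyldimethylsilyloxy)-3,7,11-trimethyldodeca-2,6,10-trien-1-yl]-5,6-epoxy-4-hydroxycyclohex-2-en-1-one | CC(=O)OCC1=CC(=O)[C@]2(C/C=C(\C)CC/C=C(\C)CC/C=C(\C)CO[Si](C)(C)C(C)(C)C)O[C@@H]2[C@@H]1O
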